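C6 of ring A (next to the ring alkene C4=C5) and C6' of ring B (next to the tertiary carbinol C5') are joined by one unbroken sp2 chain, C7 to C7'. The target is therefore the proton-shifted, ring-opened isomer of a normal polyene that carries H on C6 and a 5',6'-oxirane.
Key disconnection C7–C8: the bond is made as a Wittig C=C bond between a C10 ring-A aldehyde and a C30 ylide. Base in the same flask then removes H6, the charge runs through the chain and opens the oxirane, and C7–C8 ends as the single bond of the retro-polyene.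
The C30 ylide comes from a ring-B epoxy aldehyde (C7'=C8' Wittig) and the C20 bis(phosphonium) salt made from crocetin dialdehyde.
No carbocycle is built. Rings A and B are both ketoisophorone, reduced to the (S)- and the (R)-carbinol by the two enantiomers of one transfer-hydrogenation catalyst. C7 comes from a sulfonium methylide and C7' from CO.
Temporary rings, in order: the 5',6'-oxirane on ring B (step 6, opened in the key step) and the spiro-oxirane on ring A (step 13, opened in step 14).
Key step: step 16

Remark: carotenoid numbering is used (ring A = C1–C6 with C3–OH and C4=C5; chain C7–C15 and C15'–C7'; ring B = C1'–C6' with C3'–OH and C5'(OH)(CH3)). The C6 centre of the ring-A intermediates is carried as a mixture of epimers because the key step erases it.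
Abbreviations: TBS = tert-butyldimethylsilyl, Tf = trifluoromethanesulfonyl, DET = diethyl tartrate, NMO = N-methylmorpholine N-oxide.

Step 1
Reactants: 1 ketoisophorone
Product: 2 (4R)-4-hydroxy-2,6,6-trimethylcyclohex-2-en-1-one
Conditions: RuCl(p-cymene)[(R,R)-TsDPEN] (0.5 mol %), KOt-Bu (1 mol %), i-PrOH, 20 °C
Reagents that add atoms: none
Why: Noyori-type asymmetric transfer hydrogenation should reduce only the C4 carbonyl, because the C1 carbonyl is shielded by the gem-dimethyl carbon and the vinylic methyl group, and the (R,R)-ligand, which treats the alkenyl flank like the aryl group of an aryl ketone, sets the (R)-carbinol that becomes C3'.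

Step 2
Reactants: 2 (4R)-4-hydroxy-2,6,6-trimethylcyclohex-2-en-1-one
Product: 3 (4R)-4-(TBS-oxy)-2,6,6-trimethylcyclohex-2-en-1-one
Conditions: TBSCl, imidazole, DMF, 20 °C
Reagents that add atoms: tert-butyldimethylsilyl chloride, CC(C)(C)[Si](C)(C)Cl
Why: Imidazole-promoted silylation of a secondary alcohol, which stops base-induced isomerisation of the γ-hydroxy enone and later keeps O3' from attacking the oxirane.

Step 3
Reactants: 3 (4R)-4-(TBS-oxy)-2,6,6-trimethylcyclohex-2-en-1-one
Product: 5 (4S)-4-(TBS-oxy)-2,6,6-trimethylcyclohex-1-en-1-yl triflate, via lithium enolate 4 (not isolated)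
Conditions: LiBH(s-Bu)3, THF, −78 °C; then PhNTf2, −78 → 0 °C
Reagents that add atoms: N-phenylbis(trifluoromethanesulfonimide), O=S(=O)(N(c1ccccc1)S(=O)(=O)C(F)(F)F)C(F)(F)F
Why: Conjugate reduction with a bulky trialkylborohydride (1,2-attack is blocked by the neighbouring quaternary carbon) gives the enolate with the C5'=C6' double bond regiospecifically, and O-sulfonylation with PhNTf2 traps it as the tetrasubstituted enol triflate, the carbinol centre being untouched (its descriptor changes from R to S only through the priority rules).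

Step 4
Reactants: 5 (4S)-4-(TBS-oxy)-2,6,6-trimethylcyclohex-1-en-1-yl triflate
Product: 6 methyl (4S)-4-(TBS-oxy)-2,6,6-trimethylcyclohex-1-ene-1-carboxylate
Conditions: Pd(OAc)2 (5 mol %), PPh3 (10 mol %), CO (1 atm), MeOH, Et3N, DMF, 60 °C
Reagents that add atoms: carbon monoxide, [C-]#[O+]; methanol, CO
Why: Palladium-catalysed methoxycarbonylation of an enol triflate (oxidative addition to zerovalent palladium, CO insertion, methanolysis) brings in C7' at the hindered ring carbon.

Step 5
Reactants: 6 methyl (4S)-4-(TBS-oxy)-2,6,6-trimethylcyclohex-1-ene-1-carboxylate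
Product: 7 [(4S)-4-(TBS-oxy)-2,6,6-trimethylcyclohex-1-en-1-yl]methanol
Conditions: i-Bu2AlH (2.3 equiv), CH2Cl2, −78 °C
Reagents that add atoms: none
Why: 1,2-Reduction of the conjugated ester by i-Bu2AlH at low temperature gives the allylic alcohol that the directed epoxidation needs.

Step 6
Reactants: 7 [(4S)-4-(TBS-oxy)-2,6,6-trimethylcyclohex-1-en-1-yl]methanol
Product: 8 [(1S,4R,6S)-4-(TBS-oxy)-2,2,6-trimethyl-7-oxabicyclo[4.1.0]heptan-1-yl]methanol
Conditions: Ti(Oi-Pr)4 (20 mol %), L-(+)-DET (24 mol %), t-BuOOH, 4 Å molecular sieves, CH2Cl2, −20 °C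
Reagents that add atoms: tert-butyl hydroperoxide, CC(C)(C)OO
Why: Sharpless asymmetric epoxidation, in which the (R,R)-tartrate delivers oxygen to the same face of the allylic alcohol as in the formation of (2S,3S)-epoxy alcohols from E-allylic alcohols, sets C5' (S) and C6' under reagent control on the face anti to the C3' silyloxy group.

Step 7
Reactants: 8 [(1S,4R,6S)-4-(TBS-oxy)-2,2,6-trimethyl-7-oxabicyclo[4.1.0]heptan-1-yl]methanol
Product: 9 (1R,4R,6S)-4-(TBS-oxy)-2,2,6-trimethyl-7-oxabicyclo[4.1.0]heptane-1-carbaldehyde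
Conditions: n-Pr4N[RuO4] (5 mol %), NMO, 4 Å molecular sieves, CH2Cl2, 20 °C
Reagents that add atoms: none
Why: Ley–Griffith oxidation under neutral conditions takes the primary alcohol to the non-enolisable epoxy aldehyde without opening the oxirane.

Step 8
Reactants: 10 crocetin dialdehyde
Product: 11 all-E C20 heptaene-1,16-diol
Conditions: NaBH4, THF/MeOH, 0 °C, dark
Reagents that add atoms: none
Why: Borohydride 1,2-reduction of both conjugated aldehyde termini leaves the heptaene untouched.

Step 9
Reactants: 11 all-E C20 heptaene-1,16-diol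
Product: 12 C20 heptaene-1,16-diyl bis(triphenylphosphonium) dibromide
Conditions: PPh3·HBr (2.1 equiv), MeOH/CH2Cl2, 0 → 20 °C
Reagents that add atoms: triphenylphosphine hydrobromide, Br.c1ccc(cc1)P(c1ccccc1)c1ccccc1
Why: Acid-mediated substitution of the allylic hydroxyl groups by PPh3 through the delocalised allyl cation is the standard entry to polyenyl phosphonium salts and places phosphorus at the unhindered chain ends.

Step 10
Reactants: 9 (1R,4R,6S)-4-(TBS-oxy)-2,2,6-trimethyl-7-oxabicyclo[4.1.0]heptane-1-carbaldehyde; 12 C20 heptaene-1,16-diyl bis(triphenylphosphonium) dibromide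
Product: 14 C30 epoxy-polyenyl triphenylphosphonium bromide, via C20 mono-ylide 13 (not isolated)
Conditions: 12 (3 equiv), NaOMe (1.0 equiv), CH2Cl2/MeOH, −10 °C; then 9 (1.0 equiv), → 20 °C, dark
Reagents that add atoms: none
Why: Wittig olefination run with a deficit of base and aldehyde against an excess of the symmetric bis-salt, so that one terminus reacts, should give the (7'E)-alkene from the semistabilised ylide and the hindered aldehyde, and polyenyl ylides are known to tolerate a 5,6-oxirane at the far end of their π system.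

Step 11
Reactants: 1 ketoisophorone
Product: 15 (4S)-4-hydroxy-2,6,6-trimethylcyclohex-2-en-1-one
Conditions: RuCl(p-cymene)[(S,S)-TsDPEN] (0.5 mol %), KOt-Bu (1 mol %), i-PrOH, 20 °C
Reagents that add atoms: none
Why: Same Noyori-type transfer hydrogenation as in step 1 with the mirror-image ligand, which sets the (S)-carbinol that becomes C3.

Step 12
Reactants: 15 (4S)-4-hydroxy-2,6,6-trimethylcyclohex-2-en-1-one
Product: 16 (4S)-4-(TBS-oxy)-2,6,6-trimethylcyclohex-2-en-1-one
Conditions: TBSCl, imidazole, DMF, 20 °C
Reagents that add atoms: tert-butyldimethylsilyl chloride, CC(C)(C)[Si](C)(C)Cl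
Why: Imidazole-promoted silylation protects the carbinol against the ylide base of step 13 and the Lewis acid of step 14.

Step 13
Reactants: 16 (4S)-4-(TBS-oxy)-2,6,6-trimethylcyclohex-2-en-1-one
Product: 17 (6S)-6-(TBS-oxy)-4,8,8-trimethyl-1-oxaspiro[2.5]oct-4-ene
Conditions: Me3SI, n-BuLi, THF, −10 °C; then 16, → 20 °C
Reagents that add atoms: trimethylsulfonium iodide, C[S+](C)C.[I-]
Why: Corey–Chaykovsky epoxidation, in which the small unstabilised sulfonium methylide adds 1,2 to the hindered enone carbonyl and closes the spiro-oxirane by 3-exo-tet displacement of Me2S, brings in C7, and the new spiro centre needs no control because step 16 erases it.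

Step 14
Reactants: 17 (6S)-6-(TBS-oxy)-4,8,8-trimethyl-1-oxaspiro[2.5]oct-4-ene
Product: 18 (4S)-4-(TBS-oxy)-2,6,6-trimethylcyclohex-2-ene-1-carbaldehyde
Conditions: Sc(OTf)3 (5 mol %), CH2Cl2, −20 °C
Reagents that add atoms: none
Why: Meinwald rearrangement of a vinyl oxirane, in which the Lewis acid opens the tertiary allylic C6–O bond and a 1,2-hydride shift from C7 gives the β,γ-unsaturated aldehyde with the C4=C5 bond left in place, and both C6 epimers serve.

Step 15
Reactants: 18 (4S)-4-(TBS-oxy)-2,6,6-trimethylcyclohex-2-ene-1-carbaldehyde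
Product: 19 (4S)-4-hydroxy-2,6,6-trimethylcyclohex-2-ene-1-carbaldehyde
Conditions: HF·pyridine, pyridine, THF, 0 °C
Reagents that add atoms: none
Why: Fluoride cleavage of the silyl ether in a pyridine-buffered medium avoids enolisation of the β,γ-unsaturated aldehyde and frees the hydroxyl group that must be a non-leaving alkoxide in step 16.

Step 16
Reactants: 14 C30 epoxy-polyenyl triphenylphosphonium bromide; 19 (4S)-4-hydroxy-2,6,6-trimethylcyclohex-2-ene-1-carbaldehyde
Product: 23 3'-O-TBS ether of the target, via C30 ylide 20 (not isolated), via epoxy-polyene 21 (not isolated), via polyenyl carbanion 22 (not isolated)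
Conditions: KOt-Bu (1.0 equiv), THF, −30 °C; 19 (1.2 equiv), −30 → 0 °C; then KOt-Bu (4 equiv), DMSO/THF, 0 → 20 °C, Ar, dark; then H2O, 0 °C
Reagents that add atoms: none
Why: Proposed new method: the semistabilised ylide 20 and aldehyde 19 first undergo an ordinary Wittig olefination, which makes the C7–C8 link as a C=C bond and so closes the last gap in the π path between ring A and the oxirane of ring B (21); KOt-Bu in DMSO then removes H6, and the resulting 21-centre carbanion 22 (C4 to C7') expels the allylic C6'–O bond of the oxirane in a vinylogous E1cB step, whereby the nine chain double bonds are redrawn as ten, C7–C8 becomes the sp2–sp2 single bond of the target and the exocyclic alkenes C6=C7 and C6'=C7' and the C5' alkoxide appear together. The closest known reaction types are the base-catalysed ε-ring to β-ring isomerisation of ε-end-group carotenoids in hydroxide or alkoxide/DMSO, which runs through the same H6 deprotonation, and the E1cB opening of 5,6-epoxy end groups by an adjacent enolate in mild base; what is new is that the two are coupled through the whole polyene and run in the flask of the olefination. No ring is closed and no stereocentre is created: C5' keeps its configuration because only the C6'–O bond breaks, C3 and C3' are spectators, and the C6 centre and the C7=C8 geometry of 21 are erased, so all isomers of 21 converge. The former s-trans single bonds of the extended chain become E double bonds, and at both ring junctions the chain should turn toward the gem-dimethyl carbon (6E and 6'E) because the other rotamer presses H8 against the in-plane C5 methyl group and H8' against the C5' methyl group that stands cis to C7' on the oxirane. The step needs site-selective deprotonation, secured because H6 is the only hydrogen whose loss draws the isolated C4=C5 bond into conjugation (doubly allylic), whereas the chain methyl groups gain much less and the product has no such hydrogen left. It also needs the oxirane to be the only leaving group and to meet no internal nucleophile, secured by keeping O3 as a non-leaving alkoxide next to C4 and O3' as its silyl ether so that it cannot attack C6' across ring B.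

Step 17
Reactants: 23 3'-O-TBS ether of the target
Product: 24 target CNP0269135.1
Conditions: n-Bu4NF, THF, 0 → 20 °C, Ar, dark
Reagents that add atoms: none
Why: Fluoride-driven cleavage of the remaining silyl ether under non-acidic conditions spares the acid-labile allylic alcohols and the retro-polyene and touches no stereocentre.

Compound list
1 | ketoisophorone (2,6,6-trimethylcyclohex-2-ene-1,4-dione) | CC1=CC(=O)CC(C)(C)C1=O | starting material
2 | (4R)-4-hydroxy-2,6,6-trimethylcyclohex-2-en-1-one | CC1=C[C@H](O)CC(C)(C)C1=O | intermediate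
3 | (4R)-4-(tert-butyldimethylsilyloxy)-2,6,6-trimethylcyclohex-2-en-1-one | CC1=C[C@H](O[Si](C)(C)C(C)(C)C)CC(C)(C)C1=O | intermediate
4 | lithium (4S)-4-(tert-butyldimethylsilyloxy)-2,6,6-trimethylcyclohex-1-en-1-olate | CC1=C([O-])C(C)(C)C[C@@H](O[Si](C)(C)C(C)(C)C)C1.[Li+] | intermediate
5 | (4S)-4-(tert-butyldimethylsilyloxy)-2,6,6-trimethylcyclohex-1-en-1-yl trifluoromethanesulfonate | CC1=C(OS(=O)(=O)C(F)(F)F)C(C)(C)C[C@@H](O[Si](C)(C)C(C)(C)C)C1 | intermediate
6 | methyl (4S)-4-(tert-butyldimethylsilyloxy)-2,6,6-trimethylcyclohex-1-ene-1-carboxylate | COC(=O)C1=C(C)C[C@H](O[Si](C)(C)C(C)(C)C)CC1(C)C | intermediate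
7 | [(4S)-4-(tert-butyldimethylsilyloxy)-2,6,6-trimethylcyclohex-1-en-1-yl]methanol | OCC1=C(C)C[C@H](O[Si](C)(C)C(C)(C)C)CC1(C)C | intermediate
8 | [(1S,4R,6S)-4-(tert-butyldimethylsilyloxy)-2,2,6-trimethyl-7-oxabicyclo[4.1.0]heptan-1-yl]methanol (oxirane anti to the silyloxy group) | OC[C@]12O[C@@]1(C)C[C@H](O[Si](C)(C)C(C)(C)C)CC2(C)C | intermediate
9 | (1R,4R,6S)-4-(tert-butyldimethylsilyloxy)-2,2,6-trimethyl-7-oxabicyclo[4.1.0]heptane-1-carbaldehyde | O=C[C@]12O[C@@]1(C)C[C@H](O[Si](C)(C)C(C)(C)C)CC2(C)C | intermediate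
10 | crocetin dialdehyde (all-E-2,6,11,15-tetramethylhexadeca-2,4,6,8,10,12,14-heptaenedial) | O=C/C(C)=C/C=C/C(C)=C/C=C/C=C(C)/C=C/C=C(C)/C=O | starting material
11 | all-E-2,6,11,15-tetramethylhexadeca-2,4,6,8,10,12,14-heptaene-1,16-diol | OC/C(C)=C/C=C/C(C)=C/C=C/C=C(C)/C=C/C=C(C)/CO | intermediate
12 | all-E-2,6,11,15-tetramethylhexadeca-2,4,6,8,10,12,14-heptaene-1,16-diyl bis(triphenylphosphonium) dibromide | c1ccccc1[P+](c1ccccc1)(c1ccccc1)C/C(C)=C/C=C/C(C)=C/C=C/C=C(C)/C=C/C=C(C)/C[P+](c1ccccc1)(c1ccccc1)c1ccccc1.[Br-].[Br-] | intermediate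
13 | mono-ylide of 12 (one end Ph3P=CH, other end CH2–PPh3 bromide) | c1ccccc1[P+](c1ccccc1)(c1ccccc1)C/C(C)=C/C=C/C(C)=C/C=C/C=C(C)/C=C/C=C(C)/C=P(c1ccccc1)(c1ccccc1)c1ccccc1.[Br-] | intermediate
14 | C30 phosphonium bromide: Ph3P–C8H2 end, all-E nonaene C9=C10 to C8'=C7', ring B as (3'R,5'S,6'R)-3'-TBS-oxy-5',6'-epoxide | c1ccccc1[P+](c1ccccc1)(c1ccccc1)C/C(C)=C/C=C/C(C)=C/C=C/C=C(C)/C=C/C=C(C)/C=C/[C@]12O[C@@]1(C)C[C@H](O[Si](C)(C)C(C)(C)C)CC2(C)C.[Br-] | intermediate
15 | (4S)-4-hydroxy-2,6,6-trimethylcyclohex-2-en-1-one | CC1=C[C@@H](O)CC(C)(C)C1=O | intermediate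
16 | (4S)-4-(tert-butyldimethylsilyloxy)-2,6,6-trimethylcyclohex-2-en-1-one | CC1=C[C@@H](O[Si](C)(C)C(C)(C)C)CC(C)(C)C1=O | intermediate
17 | (6S)-6-(tert-butyldimethylsilyloxy)-4,8,8-trimethyl-1-oxaspiro[2.5]oct-4-ene (both spiro epimers) | CC1=C[C@@H](O[Si](C)(C)C(C)(C)C)CC(C)(C)C12CO2 | intermediate
18 | (4S)-4-(tert-butyldimethylsilyloxy)-2,6,6-trimethylcyclohex-2-ene-1-carbaldehyde (both C1 epimers) | CC1=C[C@@H](O[Si](C)(C)C(C)(C)C)CC(C)(C)C1C=O | intermediate
19 | (4S)-4-hydroxy-2,6,6-trimethylcyclohex-2-ene-1-carbaldehyde (both C1 epimers) | CC1=C[C@@H](O)CC(C)(C)C1C=O | intermediate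
20 | C30 ylide from 14 (Ph3P=C8H) | c1ccccc1P(c1ccccc1)(c1ccccc1)=C/C(C)=C/C=C/C(C)=C/C=C/C=C(C)/C=C/C=C(C)/C=C/[C@]12O[C@@]1(C)C[C@H](O[Si](C)(C)C(C)(C)C)CC2(C)C | intermediate
21 | normal-parity epoxy-polyene: (3S)-3-hydroxy ε-type ring A with H on C6, C7=C8 to C8'=C7' nonaene, (3'R,5'S,6'R)-3'-TBS-oxy-5',6'-epoxy ring B (drawn 7E, C6 epimers) | CC1=C[C@@H](O)CC(C)(C)C1/C=C/C(C)=C/C=C/C(C)=C/C=C/C=C(C)/C=C/C=C(C)/C=C/[C@]12O[C@@]1(C)C[C@H](O[Si](C)(C)C(C)(C)C)CC2(C)C | intermediate
22 | dipotassium salt of 21: C3 alkoxide and delocalised carbanion, drawn with the charge on C6 | CC1=C[C@@H]([O-])CC(C)(C)[C-]1/C=C/C(C)=C/C=C/C(C)=C/C=C/C=C(C)/C=C/C=C(C)/C=C/[C@]12O[C@@]1(C)C[C@H](O[Si](C)(C)C(C)(C)C)CC2(C)C.[K+].[K+] | intermediate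
23 | 3'-O-TBS ether of the target, (3S,3'R,5'S), all-E including 6E and 6'E | CC1=C[C@@H](O)CC(C)(C)\C1=C/C=C(C)/C=C/C=C(C)/C=C/C=C/C(C)=C/C=C/C(C)=C/C=C1\C(C)(C)C[C@@H](O[Si](C)(C)C(C)(C)C)C[C@]1(C)O | intermediate
24 | CNP0269135.1, (3S,3'R,5'S)-retro-carotene-3,3',5'-triol, all-E including 6E and 6'E | CC1=C[C@@H](O)CC(C)(C)\C1=C/C=C(C)/C=C/C=C(C)/C=C/C=C/C(C)=C/C=C/C(C)=C/C=C1\C(C)(C)C[C@@H](O)C[C@]1(C)O | target

Total step count: 17
Longest linear sequence: 10 steps (steps 1–7, 10, 16, 17)

Steps most likely to fail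

1. Step 16.
- What may go wrong: proton abstraction at a chain methyl group or at the hydrogens next to the oxirane instead of at H6. Premature oxirane opening by the ylide. Enolisation of the aldehyde before olefination. Loss of geometric control at the two ring junctions.
- Fallback: it sets out from 14 and 19 and returns at 23. It moves ring A to the ketone oxidation level so that only known, mild chemistry is needed.
- Only the Wittig stage is run (NaOMe, CH2Cl2/MeOH, 0 °C) and 21 is isolated.
- MnO2 in CH2Cl2 oxidises the allylic C3 hydroxyl selectively to the 3-oxo epoxy-polyene F1. In F1, H6 is the γ-hydrogen of an enone.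
- DBU in THF then suffices for the dienolate-driven E1cB opening of the oxirane. This gives the 3-oxo retro-polyene F2, whose push-pull path fixes the site of ionisation.
- Transfer hydrogenation with the catalyst of step 11 (RuCl(p-cymene)[(S,S)-TsDPEN], i-PrOH/CH2Cl2) acts on a carbonyl with the same flanks as in ketoisophorone. It restores the (3S)-carbinol and gives 23.

2. Step 10.
- What may go wrong: double olefination of the bis-salt and loss of material while an ionic polyene is purified.
- Fallback: it sets out from 11 and 9 and returns at 14. The C20 unit is desymmetrised before the coupling, and a neutral C30 compound is carried through the purification.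
- Diol 11 is treated with one equivalent of PPh3·HBr. The C20 hydroxy phosphonium bromide F3 is separated by partition from the neutral diol and from 12.
- Wittig reaction of F3 with 9 (NaOMe, CH2Cl2/MeOH) gives the C30 epoxy-polyenyl alcohol F4, which is purified by chromatography.
- PPh3·HBr at −20 °C in MeOH/CH2Cl2 converts F4 into 14.

3. Step 14.
- What may go wrong: proton loss or participation of the silyloxy group at the allyl cation stage, and drift of the ring double bond into conjugation with the aldehyde.
- Fallback: it sets out from 17 and returns at 18. The cationic hydride shift is replaced by a reductive opening through a π-allylpalladium hydride.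
- Pd2(dba)3, n-Bu3P, HCO2H and Et3N in dioxane deliver hydride to the oxygen-bearing allyl terminus. This gives the homoallylic primary alcohol F5.
- Ley–Griffith oxidation (n-Pr4N[RuO4], NMO) takes F5 to 18.

Further compounds
F1 | step 16 | 3-oxo epoxy-polyene (21 with C3=O) | CC1=CC(=O)CC(C)(C)C1/C=C/C(C)=C/C=C/C(C)=C/C=C/C=C(C)/C=C/C=C(C)/C=C/[C@]12O[C@@]1(C)C[C@H](O[Si](C)(C)C(C)(C)C)CC2(C)C
F2 | step 16 | 3-oxo retro-polyene (23 with C3=O) | CC1=CC(=O)CC(C)(C)\C1=C/C=C(C)/C=C/C=C(C)/C=C/C=C/C(C)=C/C=C/C(C)=C/C=C1\C(C)(C)C[C@@H](O[Si](C)(C)C(C)(C)C)C[C@]1(C)O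
F3 | step 10 | C20 hydroxy phosphonium bromide | OC/C(C)=C/C=C/C(C)=C/C=C/C=C(C)/C=C/C=C(C)/C[P+](c1ccccc1)(c1ccccc1)c1ccccc1.[Br-]
F4 | step 10 | C30 epoxy-polyenyl alcohol | OC/C(C)=C/C=C/C(C)=C/C=C/C=C(C)/C=C/C=C(C)/C=C/[C@]12O[C@@]1(C)C[C@H](O[Si](C)(C)C(C)(C)C)CC2(C)C
F5 | step 14 | [(4S)-4-(tert-butyldimethylsilyloxy)-2,6,6-trimethylcyclohex-2-en-1-yl]methanol | CC1=C[C@@H](O[Si](C)(C)C(C)(C)C)CC(C)(C)C1CO
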